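**Assumptions**
- The target SMILES is read as (2R,3R), i.e. 2,3-trans, with 7,4'-dihydroxy, 8,3'-diprenyl and no 5-OH.
- Once the C3 alkoxide is protonated, the two phenoxides are the only reactive oxygens. The neutral, hindered 3-OH is not acylated by a slight excess of Ac2O in the short reaction time.

**Retrosynthetic overview**
1. The target comes from lipase (hydrolase) alcoholysis of the phenolic diacetate **28** under neutral conditions.
2. **28** comes from one-pot fluoride unmasking of the tri-TBS trans-epoxy ketone **26**. Ring C closes last: the A-ring phenoxide opens the epoxide at the benzylic carbon (6-endo SN2), which inverts C2 to 2R and turns the epoxide oxygen into 3R-OH. The two phenols are then acetylated.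
3. **26** comes from the A-ring aryllithium (from bromide **25**) adding to the glycidic Weinreb amide **16**.
4. **16** comes from the B-ring cinnamyl alcohol **11** by Sharpless asymmetric epoxidation, which sets C2 and C3, followed by oxidation to the acid and Weinreb amide formation.
5. Both arenes are built first. The B-ring prenyl group is installed by Claisen rearrangement then cross-metathesis. The A-ring prenyl group is installed by ortho-lithiation and Cu-catalysed prenylation. The oxirane forms before the pyranone ring.

---

**Step 1**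
Reactants: **1** 4-hydroxybenzaldehyde; **2** allyl bromide
Product: **3** 4-(allyloxy)benzaldehyde
Conditions: K2CO3, acetone, reflux, 12 h
Reagents that add atoms: allyl bromide (**2**), C=CCBr
Why: Williamson O-alkylation of the phenoxide.

**Step 2**
Reactants: **3**
Product: **4** 3-allyl-4-hydroxybenzaldehyde
Conditions: PhNEt2, 200 °C (sealed tube), 3 h
Reagents that add atoms: none
Why: Aromatic Claisen [3,3] rearrangement. The para position is blocked, so the allyl group migrates to the ortho position.

**Step 3**
Reactants: **4**; **5** TBSCl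
Product: **6** 3-allyl-4-(tert-butyldimethylsilyloxy)benzaldehyde
Conditions: imidazole, DMF, 0 °C → rt, 4 h
Reagents that add atoms: TBSCl (**5**), CC(C)(C)[Si](C)(C)Cl
Why: Silyl protection of the phenol so that it survives the metathesis, the Ti-catalysed epoxidation and the organolithium chemistry.

**Step 4**
Reactants: **6**; **7** 2-methylbut-2-ene
Product: **8** 4-(TBSO)-3-(3-methylbut-2-en-1-yl)benzaldehyde (by-product propene)
Conditions: Hoveyda–Grubbs II (5 mol %), 1,4-benzoquinone (10 mol %), CH2Cl2, 40 °C, sealed, 16 h
Reagents that add atoms: 2-methylbut-2-ene (**7**), CC=C(C)C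
Why: Cross-metathesis converts the terminal allyl group into a prenyl group; the quinone suppresses Ru–H isomerisation to the propenyl arene.

**Step 5**
Reactants: **8**; **9** triethyl phosphonoacetate
Product: **10** ethyl (E)-3-[4-(TBSO)-3-prenylphenyl]acrylate
Conditions: DBU, LiCl, MeCN, rt, 6 h
Reagents that add atoms: triethyl phosphonoacetate (**9**), CCOC(=O)CP(=O)(OCC)OCC
Why: Masamune–Roush Horner–Wadsworth–Emmons olefination is E-selective, and the mild base leaves the aryl silyl ether intact.

**Step 6**
Reactants: **10**
Product: **11** (E)-3-[4-(TBSO)-3-prenylphenyl]prop-2-en-1-ol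
Conditions: DIBAL-H (2.5 equiv), CH2Cl2, −78 → −20 °C, 2 h; Rochelle salt work-up
Reagents that add atoms: none
Why: 1,2-Reduction of the ester to the allylic alcohol; the alkenes and the silyl ether are untouched.

**Step 7**
Reactants: **11**; **12** tert-butyl hydroperoxide
Product: **13** {(2S,3S)-3-[4-(TBSO)-3-prenylphenyl]oxiran-2-yl}methanol
Conditions: Ti(OiPr)4 (10 mol %), L-(+)-DET (12 mol %), 3 Å MS, CH2Cl2, −20 °C, 12 h; aq. NaOH/brine work-up; chromatography on Et3N-deactivated silica
Reagents that add atoms: TBHP (**12**), CC(C)(C)OO (supplies the epoxide O)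
Why: Sharpless asymmetric epoxidation. The chiral Ti–tartrate catalyst delivers oxygen to one face of the allylic alcohol, setting C2 and C3 as (2S,3S) trans. The reaction is directed by the OH, so the isolated prenyl alkene is untouched.

**Step 8**
Reactants: **13**
Product: **14** (2R,3S)-3-[4-(TBSO)-3-prenylphenyl]oxirane-2-carboxylic acid
Conditions: TEMPO (20 mol %), PhI(OAc)2 (2.5 equiv), NaHCO3 (3 equiv), MeCN/H2O (1:1), 0 °C → rt, 2 h; cold citric-acid quench to pH ~5, immediate extraction, crude acid used at once
Reagents that add atoms: water, O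
Why: TEMPO/BAIB oxidises the primary alcohol to the acid; the bicarbonate buffer neutralises the AcOH formed so the electron-rich benzylic epoxide is not opened. The epoxide carbons are untouched, and C2 changes from S to R only because the CIP priorities change.

**Step 9**
Reactants: **14**; **15** N,O-dimethylhydroxylamine hydrochloride
Product: **16** (2R,3S)-3-[4-(TBSO)-3-prenylphenyl]-N-methoxy-N-methyloxirane-2-carboxamide
Conditions: i-BuOCOCl, N-methylmorpholine, THF, −15 °C; then **15**, NMM, −15 → 0 °C
Reagents that add atoms: MeNHOMe·HCl (**15**), CNOC.Cl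
Why: Mixed-anhydride Weinreb amide formation under mild, non-acidic conditions that keep the epoxide intact.

**Step 10**
Reactants: **17** resorcinol; **18** MOMCl
Product: **19** 1,3-bis(methoxymethoxy)benzene
Conditions: NaH (2.3 equiv), THF/DMF, 0 °C → rt, 3 h
Reagents that add atoms: MOMCl (**18**), COCCl
Why: Bis-O-MOM protection; MOM is a strong ortho-directing group for the next step.

**Step 11**
Reactants: **19**; **20** prenyl bromide
Product: **21** 2-(3-methylbut-2-en-1-yl)-1,3-bis(methoxymethoxy)benzene
Conditions: n-BuLi, Et2O, 0 °C → rt, 3 h; then CuI (10 mol %), **20**, −40 °C → rt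
Reagents that add atoms: prenyl bromide (**20**), CC(C)=CCBr
Why: Directed ortho-metalation occurs at C2 between the two OMOM groups, and Cu-catalysed SN2 alkylation then gives the linear prenyl group.

**Step 12**
Reactants: **21**; **22** NBS
Product: **23** 1-bromo-2,4-bis(methoxymethoxy)-3-(3-methylbut-2-en-1-yl)benzene
Conditions: MeCN, solid NaHCO3, −20 → 0 °C, 1 h, dark
Reagents that add atoms: NBS (**22**), BrN1C(=O)CCC1=O
Why: Electrophilic aromatic bromination occurs at the position ortho to one OMOM and para to the other. The dialkoxyarene is far more nucleophilic than the trisubstituted alkene.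

**Step 13**
Reactants: **23**
Product: **24** 4-bromo-2-(3-methylbut-2-en-1-yl)benzene-1,3-diol
Conditions: TsOH·H2O (0.3 equiv), MeOH, 40 °C, 6 h
Reagents that add atoms: none
Why: Acid methanolysis of the MOM acetals; mild acid and low temperature avoid prenyl–phenol cyclisation.

**Step 14**
Reactants: **24**; **5** TBSCl
Product: **25** 1-bromo-2,4-bis(TBSO)-3-(3-methylbut-2-en-1-yl)benzene
Conditions: imidazole, DMF, 50 °C, 24 h (TBSCl 3 equiv)
Reagents that add atoms: TBSCl (**5**), CC(C)(C)[Si](C)(C)Cl
Why: TBS ethers tolerate the aryllithium step and aqueous work-up and are later removed by fluoride; the forcing conditions are needed for the phenol flanked by Br and prenyl.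

**Step 15**
Reactants: **25**; **16**
Product: **26** (2,4-bis(TBSO)-3-prenylphenyl)[(2R,3S)-3-(4-TBSO-3-prenylphenyl)oxiran-2-yl]methanone
Conditions: t-BuLi (2.1 equiv to **25**), THF, −78 °C, 15 min; then **16** (0.8 equiv to **25**), −78 °C, 1 h; sat. NH4Cl at −78 °C
Reagents that add atoms: none (both fragments are listed as reactants)
Why: Bromine–lithium exchange followed by Weinreb acylation. The stable chelated tetrahedral intermediate prevents over-addition, and the epoxide stereocentres are untouched, giving the trans-epoxy ketone (αR,βS).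

**Step 16**
Reactants: **26**; **27** acetic anhydride
Product: **28** (2R,3R)-7-acetoxy-2-(4-acetoxy-3-prenylphenyl)-3-hydroxy-8-prenylchroman-4-one
Conditions: TBAT (anhydrous fluoride, 3.2 equiv), THF, 0 °C, 1.5 h; then AcOH (1.2 equiv), then Ac2O (2.4 equiv), 0 °C, 30 min; aq. NaHCO3 work-up; chromatography and recrystallisation
Reagents that add atoms: acetic anhydride (**27**), CC(=O)OC(C)=O
Why: Fluoride cleaves the two ketone-conjugated A-ring silyl ethers first, and the 2'-phenoxide opens the benzylic epoxide carbon intramolecularly (6-endo-tet SN2), which inverts that carbon from S to R (2R). The α-carbon keeps its configuration and becomes 3R-OH, giving the 2,3-trans ring. The B-ring silyl ether is cleaved last, after ring closure, and the 7-phenoxide makes the A-ring aryloxide a poor leaving group, which disfavours quinone-methide racemisation at C2. AcOH protonates the C3 alkoxide so that Ac2O acylates only the two phenoxides, giving a stable, crystalline diacetate, and the free polyphenol is never isolated.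

**Step 17**
Reactants: **28**
Product: **29** (2R,3R)-3-hydroxyglabrol (target)
Conditions: Novozym 435 (immobilised Candida antarctica lipase B), n-BuOH (10 equiv), MTBE, 35 °C, 48 h; filter and concentrate
Reagents that add atoms: none (n-BuOH leaves as BuOAc)
Why: Lipase (a hydrolase) catalysed alcoholysis cleaves the phenolic aryl acetates chemoselectively at neutral pH. With no acid or base present, the 3-hydroxychromanone cannot epimerise, retro-oxa-Michael open or be oxidised, the prenyl phenols cannot cyclise, and C2 and C3 are not touched.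

---

**Compound list**

| No. | Name | SMILES | Role |
|---|---|---|---|
| 1 | 4-hydroxybenzaldehyde | O=Cc1ccc(O)cc1 | starting material |
| 2 | allyl bromide | C=CCBr | starting material |
| 3 | 4-(allyloxy)benzaldehyde | C=CCOc1ccc(C=O)cc1 | intermediate |
| 4 | 3-allyl-4-hydroxybenzaldehyde | C=CCc1cc(C=O)ccc1O | intermediate |
| 5 | TBSCl | CC(C)(C)[Si](C)(C)Cl | starting material |
| 6 | 3-allyl-4-(TBSO)benzaldehyde | C=CCc1cc(C=O)ccc1O[Si](C)(C)C(C)(C)C | intermediate |
| 7 | 2-methylbut-2-ene | CC=C(C)C | starting material |
| 8 | 4-(TBSO)-3-prenylbenzaldehyde | CC(C)=CCc1cc(C=O)ccc1O[Si](C)(C)C(C)(C)C | intermediate |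
| 9 | triethyl phosphonoacetate | CCOC(=O)CP(=O)(OCC)OCC | starting material |
| 10 | ethyl (E)-3-[4-(TBSO)-3-prenylphenyl]acrylate | CCOC(=O)/C=C/c1ccc(O[Si](C)(C)C(C)(C)C)c(CC=C(C)C)c1 | intermediate |
| 11 | (E)-3-[4-(TBSO)-3-prenylphenyl]prop-2-en-1-ol | OC/C=C/c1ccc(O[Si](C)(C)C(C)(C)C)c(CC=C(C)C)c1 | intermediate |
| 12 | tert-butyl hydroperoxide | CC(C)(C)OO | starting material |
| 13 | (2S,3S)-epoxy alcohol | CC(C)=CCc1cc([C@@H]2O[C@H]2CO)ccc1O[Si](C)(C)C(C)(C)C | intermediate |
| 14 | (2R,3S)-epoxy acid | CC(C)=CCc1cc([C@@H]2O[C@H]2C(=O)O)ccc1O[Si](C)(C)C(C)(C)C | intermediate |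
| 15 | N,O-dimethylhydroxylamine hydrochloride | CNOC.Cl | starting material |
| 16 | (2R,3S)-glycidic Weinreb amide | CC(C)=CCc1cc([C@@H]2O[C@H]2C(=O)N(C)OC)ccc1O[Si](C)(C)C(C)(C)C | intermediate |
| 17 | resorcinol | Oc1cccc(O)c1 | starting material |
| 18 | MOMCl | COCCl | starting material |
| 19 | 1,3-bis(methoxymethoxy)benzene | COCOc1cccc(OCOC)c1 | intermediate |
| 20 | prenyl bromide | CC(C)=CCBr | starting material |
| 21 | 2-prenyl-1,3-bis(MOMO)benzene | COCOc1cccc(OCOC)c1CC=C(C)C | intermediate |
| 22 | N-bromosuccinimide | BrN1C(=O)CCC1=O | starting material |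
| 23 | 1-bromo-2,4-bis(MOMO)-3-prenylbenzene | COCOc1ccc(Br)c(OCOC)c1CC=C(C)C | intermediate |
| 24 | 4-bromo-2-prenylresorcinol | CC(C)=CCc1c(O)ccc(Br)c1O | intermediate |
| 25 | 1-bromo-2,4-bis(TBSO)-3-prenylbenzene | CC(C)=CCc1c(O[Si](C)(C)C(C)(C)C)ccc(Br)c1O[Si](C)(C)C(C)(C)C | intermediate |
| 26 | trans-epoxy ketone (αR,βS) | CC(C)=CCc1cc([C@@H]2O[C@H]2C(=O)c3ccc(O[Si](C)(C)C(C)(C)C)c(CC=C(C)C)c3O[Si](C)(C)C(C)(C)C)ccc1O[Si](C)(C)C(C)(C)C | intermediate |
| 27 | acetic anhydride | CC(=O)OC(C)=O | starting material |
| 28 | 7,4'-di-O-acetyl-3-hydroxyglabrol, (2R,3R) | CC(C)=CCc1cc([C@H]2Oc3c(ccc(OC(C)=O)c3CC=C(C)C)C(=O)[C@@H]2O)ccc1OC(C)=O | intermediate |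
| 29 | 3-hydroxyglabrol, (2R,3R) | CC(C)=CCc1cc([C@H]2Oc3c(ccc(O)c3CC=C(C)C)C(=O)[C@@H]2O)ccc1O | target |

---

**Totals**
- Total steps: 17 (B-ring branch steps 1–9, A-ring branch steps 10–14, then steps 15–17).
- Longest linear sequence: 12 steps (steps 1–9, then 15, 16 and 17).

**Three steps most likely to fail**
1. **Step 15, aryllithium addition to the epoxy Weinreb amide.** Risks are α-deprotonation or opening of the epoxide and O→C silyl migration in the ortho-silyloxy aryllithium. Fallback: oxidise **13** to the epoxy aldehyde (SO3·py/DMSO/Et3N), add the same aryllithium from **25**, then oxidise the carbinol mixture with Dess–Martin periodinane to give **26**. This bypasses the sensitive epoxy acid and the amide.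
2. **Step 16, desilylative 6-endo closure.** Risks are 5-exo aurone formation and quinone-methide-type ionisation eroding C2 stereochemistry. Fallback: carry the B-ring phenol as a MOM ether instead of TBS through steps 3–9 and 15. Unmask only the A-ring silyl ethers and close the ring with K2CO3/MeOH, so the B-ring oxygen stays masked during cyclisation. Then remove the MOM group with PPTS/t-BuOH and omit the acetylation and lipase steps.
3. **Step 17, lipase alcoholysis.** The ortho-prenyl aryl acetates may react slowly or incompletely. Fallback: drop the enzyme and cleave the acetates with hydrazinium acetate (NH2NH2·AcOH, DMF, rt), a near-neutral aminolysis selective for phenolic acetates.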